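**Strategy.** The target is a C2-symmetric 7,7′-linked dimer of a 2-hydroxy-2-methylbenzofuran-3(2H)-one, so both halves are built at once on a preformed biaryl. Everything rests on disconnecting, in each furanone ring, the bond between the ketone carbon C3 and the hemiketal carbon C2. The precursor is a symmetric biaryl bis(2-vinyloxybenzaldehyde): on each arene the formyl carbon (future C3, on C3a) sits next to the O-vinyl group (future O1–C2, on C7a). One NHC-catalysed double hydroacylation closes both five-membered rings through C3–C2 bond formation and turns the vinyl CH2 into the C2 methyl. The C2 oxygens are then added with catalyst control and kept silylated until the end.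

Key step: step 7

Remark: the biaryl axis is not defined in the target and is left uncontrolled (4–14 are used as axial racemates); because the hemiketal carbons C2/C2′ can epimerise by ring–chain tautomerism once an alkoxide forms, they are carried as silyl ketals and freed only in the last operation.

Step 1
Reactants: 1 3-hydroxy-4,5-dimethoxybenzaldehyde
Product: 2 3-hydroxy-2-iodo-4,5-dimethoxybenzaldehyde
Conditions: ICl (1.1 equiv), pyridine, 1,4-dioxane, rt
Reagents that add atoms: iodine monochloride, ClI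
Why: Electrophilic aromatic iodination; the free phenol directs to its only open ortho position C2 (also para to the 5-methoxy group), the same site selectivity as in the 2-halogenation of isovanillin.

Step 2
Reactants: 2 3-hydroxy-2-iodo-4,5-dimethoxybenzaldehyde
Product: 3 3-(benzyloxy)-2-iodo-4,5-dimethoxybenzaldehyde
Conditions: BnBr, K2CO3, DMF, rt
Reagents that add atoms: benzyl bromide, BrCc1ccccc1
Why: Williamson ether synthesis on the phenoxide; the benzyl ether should survive every later step and leave by neutral hydrogenolysis.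

Step 3
Reactants: 3 3-(benzyloxy)-2-iodo-4,5-dimethoxybenzaldehyde (two molecules)
Product: 4 6,6'-bis(benzyloxy)-4,4',5,5'-tetramethoxy-[1,1'-biphenyl]-2,2'-dicarbaldehyde
Conditions: activated Cu powder (4 equiv), DMF, 140 °C, argon
Reagents that add atoms: none
Why: Ullmann homocoupling; the ortho-formyl group activates the C–I bond toward copper, and 2-iodo-3-alkoxybenzaldehydes are established substrates for tetra-ortho-substituted biaryls.

Step 4
Reactants: 4 6,6'-bis(benzyloxy)-4,4',5,5'-tetramethoxy-[1,1'-biphenyl]-2,2'-dicarbaldehyde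
Product: 6 6,6'-bis(benzyloxy)-4,4',5,5'-tetramethoxy-[1,1'-biphenyl]-2,2'-diol, via bis-formate 5 (not isolated)
Conditions: mCPBA (3 equiv), CH2Cl2, 0 °C to rt; then K2CO3 (cat.), MeOH, rt
Reagents that add atoms: meta-chloroperoxybenzoic acid, OOC(=O)c1cccc(Cl)c1
Why: Baeyer–Villiger (Dakin-type) oxidation, in which the electron-rich aryl group (para-methoxy to the formyl carbon) migrates in the Criegee intermediate to give the aryl formate that methanolysis cleaves to the phenol.

Step 5
Reactants: 6 6,6'-bis(benzyloxy)-4,4',5,5'-tetramethoxy-[1,1'-biphenyl]-2,2'-diol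
Product: 8 6,6'-bis(benzyloxy)-2,2'-dihydroxy-4,4',5,5'-tetramethoxy-[1,1'-biphenyl]-3,3'-dicarbaldehyde, via bis(hydroxymethyl) biphenol 7 (not isolated)
Conditions: MgCl2 (anhydrous), Et3N, paraformaldehyde, MeCN, reflux
Reagents that add atoms: paraformaldehyde (reacting as formaldehyde), C=O
Why: Casnati–Skattebøl ortho-formylation, in which the magnesium phenoxide delivers formaldehyde to the single free ring position (ortho to the hydroxyl) and the salicyl alkoxide is oxidised by a second formaldehyde through Oppenauer-type hydride transfer.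

Step 6
Reactants: 8 6,6'-bis(benzyloxy)-2,2'-dihydroxy-4,4',5,5'-tetramethoxy-[1,1'-biphenyl]-3,3'-dicarbaldehyde
Product: 9 6,6'-bis(benzyloxy)-4,4',5,5'-tetramethoxy-2,2'-bis(vinyloxy)-[1,1'-biphenyl]-3,3'-dicarbaldehyde
Conditions: 2,4,6-trivinylcyclotriboroxane–pyridine complex, Cu(OAc)2, pyridine, 4 Å MS, CH2Cl2, rt, dry air
Reagents that add atoms: 2,4,6-trivinylcyclotriboroxane (pyridine complex), C=CB1OB(C=C)OB(C=C)O1
Why: Chan–Lam-type copper-mediated O-vinylation (vinyl transfer from boron to copper, then C–O reductive elimination from trivalent copper), which runs at room temperature and tolerates aldehydes and benzyl ethers.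

Step 7
Reactants: 9 6,6'-bis(benzyloxy)-4,4',5,5'-tetramethoxy-2,2'-bis(vinyloxy)-[1,1'-biphenyl]-3,3'-dicarbaldehyde
Product: 10 6,6'-bis(benzyloxy)-4,4',5,5'-tetramethoxy-2,2'-dimethyl-[7,7'-bibenzofuran]-3,3'(2H,2'H)-dione (mixture of C2 epimers)
Conditions: 2-mesityl-6,7-dihydro-5H-pyrrolo[2,1-c][1,2,4]triazol-2-ium tetrafluoroborate (20 mol%), DBU (20 mol%), degassed 1,4-dioxane, 120 °C, argon
Reagents that add atoms: none
Why: The carbene adds to each formyl group to give a Breslow intermediate whose nucleophilic carbon (future C3) lies over the O-vinyl group on the neighbouring ring carbon; C3–C2 bond formation at the oxygen-bearing vinyl carbon is coupled with proton transfer from the Breslow hydroxyl to the terminal CH2 (concerted ene-like path or oxocarbenium ion pair), and loss of the carbene gives the ketone. The closest known reaction type is the NHC-catalysed intramolecular hydroacylation of enol ethers and unactivated alkenes, which converts 2-(alkenyloxy)benzaldehydes into benzofuranones and chromanones. Each furanone ring closes in the 5-exo-trig mode. The two new C2–H stereocentres form without control, which is harmless because step 8 planarises them. The step needs Markovnikov regiochemistry (methyl on C2, no six-membered chromanone) and cyclisation in preference to intermolecular benzoin coupling; the enol ether polarisation puts the proton on the terminal carbon, and the hindered 2,6-dioxygenated aldehydes are poor benzoin partners. Because 9 is C2-symmetric, both ends react under one set of conditions and no desymmetrisation is required.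

Step 8
Reactants: 10 6,6'-bis(benzyloxy)-4,4',5,5'-tetramethoxy-2,2'-dimethyl-[7,7'-bibenzofuran]-3,3'(2H,2'H)-dione
Product: 11 6,6'-bis(benzyloxy)-4,4',5,5'-tetramethoxy-2,2'-dimethyl-3,3'-bis[(triethylsilyl)oxy]-7,7'-bibenzofuran
Conditions: TESOTf (2.6 equiv), Et3N, CH2Cl2, 0 °C
Reagents that add atoms: triethylsilyl trifluoromethanesulfonate, CC[Si](CC)(CC)OS(=O)(=O)C(F)(F)F
Why: Soft enolisation and O-silylation of the ketones; C2 is the only enolisable position, and the aromatic 3-silyloxybenzofuran formed erases the uncontrolled C2–H centres.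

Step 9
Reactants: 11 6,6'-bis(benzyloxy)-4,4',5,5'-tetramethoxy-2,2'-dimethyl-3,3'-bis[(triethylsilyl)oxy]-7,7'-bibenzofuran
Product: 13 (2S,2'S)-6,6'-bis(benzyloxy)-4,4',5,5'-tetramethoxy-2,2'-dimethyl-2,2'-bis[(triethylsilyl)oxy]-[7,7'-bibenzofuran]-3,3'(2H,2'H)-dione, via bis(silyloxy epoxide) 12 (not isolated)
Conditions: (S,S)-Mn(salen)Cl [chloro(N,N'-bis(3,5-di-tert-butylsalicylidene)-1,2-cyclohexanediaminato)manganese, trivalent manganese] (10 mol%), PhIO (2.5 equiv), 4-phenylpyridine N-oxide, 4 Å MS, CH2Cl2, −20 to 0 °C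
Reagents that add atoms: iodosylbenzene, O=Ic1ccccc1
Why: Jacobsen–Katsuki oxygen-atom transfer to the cyclic, aryl-conjugated enol ether followed by Rubottom-type epoxide opening with 1,4-silyl shift; the chiral oxomanganese salen complex picks the enol ether face at each C2 (catalyst control, (S,S) ligand chosen by analogy with its facial sense on indene-type olefins), and because the new C2–O bond is never broken afterwards both centres should arrive as locked (S)-silyl ketals.

Step 10
Reactants: 13 (2S,2'S)-6,6'-bis(benzyloxy)-4,4',5,5'-tetramethoxy-2,2'-dimethyl-2,2'-bis[(triethylsilyl)oxy]-[7,7'-bibenzofuran]-3,3'(2H,2'H)-dione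
Product: 15 (2R,2'R)-2,2',6,6'-tetrahydroxy-4,4',5,5'-tetramethoxy-2,2'-dimethyl-[7,7'-bibenzofuran]-3,3'(2H,2'H)-dione, via debenzylated bis(silyl ketal) 14 (not isolated)
Conditions: H2 (1 atm), 10% Pd/C, THF, rt; filter; then HF·pyridine, pyridine, THF, 0 °C; pH 7 buffer work-up
Reagents that add atoms: none
Why: Hydrogenolysis of the two aryl benzyl ethers under neutral conditions, then acid-assisted fluoride cleavage of the Si–O bonds only, so the C2–O bonds stay intact, no free alkoxide is formed and the hemiketals should be released with retention as (2R,2'R) (the descriptor changes from S to R only because hydrogen replaces silicon in the priority order).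

**Compound list**

1 | 3-hydroxy-4,5-dimethoxybenzaldehyde | COc1cc(C=O)cc(O)c1OC | starting material
2 | 3-hydroxy-2-iodo-4,5-dimethoxybenzaldehyde | COc1cc(C=O)c(I)c(O)c1OC | intermediate
3 | 3-(benzyloxy)-2-iodo-4,5-dimethoxybenzaldehyde | COc1cc(C=O)c(I)c(OCc2ccccc2)c1OC | intermediate
4 | 6,6'-bis(benzyloxy)-4,4',5,5'-tetramethoxy-[1,1'-biphenyl]-2,2'-dicarbaldehyde (axial racemate) | COc1cc(C=O)c(-c2c(C=O)cc(OC)c(OC)c2OCc4ccccc4)c(OCc5ccccc5)c1OC | intermediate
5 | 6,6'-bis(benzyloxy)-4,4',5,5'-tetramethoxy-[1,1'-biphenyl]-2,2'-diyl diformate (bis-formate, not isolated) | COc1cc(OC=O)c(-c2c(OC=O)cc(OC)c(OC)c2OCc4ccccc4)c(OCc5ccccc5)c1OC | intermediate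
6 | 6,6'-bis(benzyloxy)-4,4',5,5'-tetramethoxy-[1,1'-biphenyl]-2,2'-diol | COc1cc(O)c(-c2c(O)cc(OC)c(OC)c2OCc4ccccc4)c(OCc5ccccc5)c1OC | intermediate
7 | 6,6'-bis(benzyloxy)-3,3'-bis(hydroxymethyl)-4,4',5,5'-tetramethoxy-[1,1'-biphenyl]-2,2'-diol (present as magnesium salt, not isolated) | COc1c(CO)c(O)c(-c2c(O)c(CO)c(OC)c(OC)c2OCc4ccccc4)c(OCc5ccccc5)c1OC | intermediate
8 | 6,6'-bis(benzyloxy)-2,2'-dihydroxy-4,4',5,5'-tetramethoxy-[1,1'-biphenyl]-3,3'-dicarbaldehyde | COc1c(C=O)c(O)c(-c2c(O)c(C=O)c(OC)c(OC)c2OCc4ccccc4)c(OCc5ccccc5)c1OC | intermediate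
9 | 6,6'-bis(benzyloxy)-4,4',5,5'-tetramethoxy-2,2'-bis(vinyloxy)-[1,1'-biphenyl]-3,3'-dicarbaldehyde | COc1c(C=O)c(OC=C)c(-c2c(OC=C)c(C=O)c(OC)c(OC)c2OCc4ccccc4)c(OCc5ccccc5)c1OC | intermediate
10 | 6,6'-bis(benzyloxy)-4,4',5,5'-tetramethoxy-2,2'-dimethyl-[7,7'-bibenzofuran]-3,3'(2H,2'H)-dione (C2 and C2' unassigned, mixture of epimers) | COc1c(OCc4ccccc4)c(-c2c(OCc5ccccc5)c(OC)c(OC)c3c2OC(C)C3=O)c2c(c1OC)C(=O)C(C)O2 | intermediate
11 | 6,6'-bis(benzyloxy)-4,4',5,5'-tetramethoxy-2,2'-dimethyl-3,3'-bis[(triethylsilyl)oxy]-7,7'-bibenzofuran | COc1c(OCc4ccccc4)c(-c2c(OCc5ccccc5)c(OC)c(OC)c3c(O[Si](CC)(CC)CC)c(C)oc23)c2oc(C)c(O[Si](CC)(CC)CC)c2c1OC | intermediate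
12 | (2S,3R,2'S,3'R)-bis(2,3-epoxide) of 11, each epoxide oxygen on the face that becomes the C2–OSi bond of 13 (not isolated) | COc1c(OCc4ccccc4)c(-c2c(OCc5ccccc5)c(OC)c(OC)c3c2O[C@@]6(C)O[C@@]36O[Si](CC)(CC)CC)c2c(c1OC)[C@]7(O[Si](CC)(CC)CC)O[C@]7(C)O2 | intermediate
13 | (2S,2'S)-6,6'-bis(benzyloxy)-4,4',5,5'-tetramethoxy-2,2'-dimethyl-2,2'-bis[(triethylsilyl)oxy]-[7,7'-bibenzofuran]-3,3'(2H,2'H)-dione | COc1c(OCc4ccccc4)c(-c2c(OCc5ccccc5)c(OC)c(OC)c3c2O[C@@](C)(O[Si](CC)(CC)CC)C3=O)c2c(c1OC)C(=O)[C@](C)(O[Si](CC)(CC)CC)O2 | intermediate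
14 | (2S,2'S)-6,6'-dihydroxy-4,4',5,5'-tetramethoxy-2,2'-dimethyl-2,2'-bis[(triethylsilyl)oxy]-[7,7'-bibenzofuran]-3,3'(2H,2'H)-dione (not isolated) | COc1c(O)c(-c2c(O)c(OC)c(OC)c3c2O[C@@](C)(O[Si](CC)(CC)CC)C3=O)c2c(c1OC)C(=O)[C@](C)(O[Si](CC)(CC)CC)O2 | intermediate
15 | (2R,2'R)-2,2',6,6'-tetrahydroxy-4,4',5,5'-tetramethoxy-2,2'-dimethyl-[7,7'-bibenzofuran]-3,3'(2H,2'H)-dione | COc1c(O)c(-c2c(O)c(OC)c(OC)c3c2O[C@@](C)(O)C3=O)c2c(c1OC)C(=O)[C@](C)(O)O2 | target

**Count and risks**

Total step count: 10. Longest linear sequence: 10 steps (fully linear, two-directional from step 3 on).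

Steps most likely to fail:

1. Step 7 (key step). Carbene addition to the hindered, electron-rich aldehydes may be slow, and the enolisable product may undergo base-mediated aldol reaction or autoxidation before both rings have closed. Fallback, setting out from 8 and coming back at 10: acetalise both chelated phenols with ethyl vinyl ether (PPTS, CH2Cl2) to the bis(1-ethoxyethyl) ether 6,6'-bis(benzyloxy)-2,2'-bis(1-ethoxyethoxy)-4,4',5,5'-tetramethoxy-[1,1'-biphenyl]-3,3'-dicarbaldehyde F1. Irradiate (350 nm, degassed benzene) so that each excited aldehyde abstracts the acetal hydrogen and the 1,5-biradical closes the same C3–C2 bond (Norrish–Yang photocyclisation of an ortho-alkoxyaryl aldehyde), giving 6,6'-bis(benzyloxy)-2,2'-diethoxy-4,4',5,5'-tetramethoxy-2,2'-dimethyl-2,2',3,3'-tetrahydro-[7,7'-bibenzofuran]-3,3'-diol F2. Camphorsulfonic acid (cat.) in toluene at 80 °C then expels ethanol, and the enol tautomerises to 10.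

2. Step 9. Facial discrimination on a tetrasubstituted enol ether may be poor or opposite to the indene analogy, uncatalysed background oxidation may compete, and the stereogenic axis may oppose the catalyst in one atropisomer. Fallback, setting out from 11 and coming back at 13: oxidise without stereocontrol with dimethyldioxirane (acetone, −40 °C, Rubottom oxidation) to the stereoisomer mixture of 6,6'-bis(benzyloxy)-4,4',5,5'-tetramethoxy-2,2'-dimethyl-2,2'-bis[(triethylsilyl)oxy]-[7,7'-bibenzofuran]-3,3'(2H,2'H)-dione F3, and separate the (2S,2'S) isomer 13 by preparative HPLC on a chiral stationary phase (resolution of the locked silyl ketals instead of catalyst control).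

3. Step 6. Vinyl transfer and C–O coupling may stall at a hydrogen-bonded, doubly ortho-substituted phenol, and the vinylboron reagent may be consumed by oxidative homocoupling. Fallback, setting out from 8 and coming back at 9: alkylate with excess 1,2-dibromoethane (K2CO3, DMF, 60 °C) to 6,6'-bis(benzyloxy)-2,2'-bis(2-bromoethoxy)-4,4',5,5'-tetramethoxy-[1,1'-biphenyl]-3,3'-dicarbaldehyde F4, then eliminate HBr with KOtBu (THF, 0 °C) to give 9.

Further compounds
F1 | step 7 | 6,6'-bis(benzyloxy)-2,2'-bis(1-ethoxyethoxy)-4,4',5,5'-tetramethoxy-[1,1'-biphenyl]-3,3'-dicarbaldehyde (acetal centres unassigned) | COc1c(C=O)c(OC(C)OCC)c(-c2c(OC(C)OCC)c(C=O)c(OC)c(OC)c2OCc4ccccc4)c(OCc5ccccc5)c1OC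
F2 | step 7 | 6,6'-bis(benzyloxy)-2,2'-diethoxy-4,4',5,5'-tetramethoxy-2,2'-dimethyl-2,2',3,3'-tetrahydro-[7,7'-bibenzofuran]-3,3'-diol (stereoisomer mixture) | COc1c(OCc4ccccc4)c(-c2c(OCc5ccccc5)c(OC)c(OC)c3c2OC(C)(OCC)C3O)c2c(c1OC)C(O)C(C)(OCC)O2
F3 | step 9 | 6,6'-bis(benzyloxy)-4,4',5,5'-tetramethoxy-2,2'-dimethyl-2,2'-bis[(triethylsilyl)oxy]-[7,7'-bibenzofuran]-3,3'(2H,2'H)-dione (stereoisomer mixture) | COc1c(OCc4ccccc4)c(-c2c(OCc5ccccc5)c(OC)c(OC)c3c2OC(C)(O[Si](CC)(CC)CC)C3=O)c2c(c1OC)C(=O)C(C)(O[Si](CC)(CC)CC)O2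
F4 | step 6 | 6,6'-bis(benzyloxy)-2,2'-bis(2-bromoethoxy)-4,4',5,5'-tetramethoxy-[1,1'-biphenyl]-3,3'-dicarbaldehyde | COc1c(C=O)c(OCCBr)c(-c2c(OCCBr)c(C=O)c(OC)c(OC)c2OCc4ccccc4)c(OCc5ccccc5)c1OC
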